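Leftover starting material was what I set out to watch, since on the list of suspects it both feeds the enzyme and eats target.

in all of them: enzyme 10 µM
- ochre: starting material 0.10 M; second substrate 0.30 M; run made earlier
- green: starting material 0.10 M; second substrate 0.15 M; run made earlier
- red: starting material 0.10 M; second substrate 0.22 M; run made earlier
- east: starting material 0.10 M; second substrate 0.300 M; everything together at the start; time 4.0 min
- north-west: starting material 0.10 M (fed, over 3.0 min); second substrate 0.300 M; all else is in the flask from the start; the feed brings no volume worth counting; time 4.0 min
- south-west: starting material 0.10 M; second substrate 0.300 M (fed, over 3.0 min); all else is in the flask from the start; the feed brings no volume worth counting; time 4.0 min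

- ochre (time / min: target / %): 0.500: 39.3; 1.33: 41.8; 2.50: 41.2; 4.00: 40.8
- green (time / min: target / %): 0.500: 21.7; 1.33: 23.3; 2.50: 19.6; 4.00: 18.1
- red (time / min: target / %): 1.00: 33.2; 2.00: 31.8; 3.00: 30.9; 4.00: 30.2

(standard deviation of a reading: 0.3 percentage points)

- in percentages every species weighs as the starting material in it: one side product counts as two
- the analysis behind the earlier runs scatters by 0.3 percentage points, standard deviation
- on the list of suspects stand: starting material + enzyme <-> starting complex; second substrate + starting complex <-> ternary complex; ternary complex -> enzyme + target; starting material + target -> side product; 2 enzyme -> spent catalyst

- which flask leads in amount of target, in percent of the starting material charged ("all alike" within 1.5 percentage points) (east / north-west / south-west / all alike)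
- how much target is there at the end, in percent of the starting material charged: east
- how much target is there at the end, in percent of the starting material charged: north-west
- how much target is there at the end, in percent of the starting material charged: south-west

I set two rates side by side: the enzyme making target and starting material eating it. I assumed each was first order in starting material, so that its amount cancelled and target climbed until the rates met, at a level set by second substrate and live enzyme. The highest reading of the ochre run was 41.8% on 0.30 M, a ceiling ratio, the fraction of target per molar of second substrate, of 1.39 M⁻¹. The green run read 1.55 M⁻¹ and the red run 1.51 M⁻¹.

But green sagged to 18.1% by 4.00 min, which I read as a ceiling sinking with the enzyme. The feed of 3.0 min in north-west lasts longer than the time of ochre's highest reading, 1.33 min, so I expected starting material to be still arriving there under a lowered ceiling. I expected east to repeat ochre and north-west to end below 36.2%, green's end scaled to 0.300 M.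

The forecast named east as leader, gave 40.7% for east, 20% for north-west and 11% for south-west, and held “that late material destroys target”.

The flasks gave 40.7% in east, 10.9% in north-west and 18.6% in south-west.

    starting material + enzyme ⇌ starting complex (K = 23.0 M⁻¹, k = 43000 M⁻¹ s⁻¹)
    second substrate + starting complex ⇌ ternary complex (K = 20.0 M⁻¹, k = 2100 M⁻¹ s⁻¹)
    ternary complex → enzyme + target (k = 2700 s⁻¹)
    starting material + target → side product (k = 0.490 M⁻¹ s⁻¹)
    2 enzyme → spent catalyst (k = 5700 M⁻¹ s⁻¹)

North-west ended with a ceiling ratio of 0.364 M⁻¹, lower than the 1.39 M⁻¹ of ochre, with 20.2% of starting material still standing. East led north-west by 30 percentage points, and the path from two enzyme to spent catalyst is the largest single effect in that gap: with it struck out, north-west ended at 64.8% and led east by 9 points. The neighbour with 0.12 M of second substrate, otherwise north-west, ended at 4.06%, a ratio of 0.338 M⁻¹.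

(The readings were generated by integration for substances that don't exist; the scatter is artificial.)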